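## Analysis of the target

Diacarperoxide B is a monocyclic 1,2-dioxane (ring atoms O1, O2, C3, C4, C5, C6; O2 on C3, O1 on C6) with no carbocycle. C3 carries H and the methyl propanoate arm C1–C2 (with 2-CH3). C6 is a fully substituted peroxy carbon that carries a methyl group and the chain C7–C15, which holds a ketone at C9, a gem-dimethyl quaternary carbon C10 and a methyl ketone at C14. There are three stereocentres. C2 (S) and C3 (S) are contiguous and anti (2-CH3 and O2 on opposite sides of the C1–C4 zig-zag). C6 (R) lies 1,4 across the ring from C3 with the C7 chain cis to the propanoate arm, so in the chair with that arm equatorial the C7 chain is axial and the 6-methyl equatorial. The sensitive groups are the O–O bond (low-valent metals, phosphines, hydrides, hydrogenation catalysts), the C3–H next to the peroxide (base-induced Kornblum–DeLaMare cleavage), the β-peroxy ester (retro-oxa-Michael, epimerisable C2) and two enolisable ketones. The hard problem is C6: its two carbon arms, CH3 and CH2CH2R, are almost equal in size, so a ring closure that forms a C–O bond at C6 cannot tell them apart, and tertiary hydroperoxides cannot be made stereospecifically from tertiary alcohols. The feature the route uses is that C6 is a ketal-level carbon once the C6–C7 bond is cut, and at the same time lies γ to the C9 carbonyl (C6–C7–C8–C9=O). C6–C7 is therefore the bond between a ring peroxycarbenium ion and a C7–C8–C9 ketone homoenolate, and in such a ring cation the C3 substituent can dictate the face of attack.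

## Retrosynthetic reasoning

**C6–C7 (key disconnection).** Target 21 is cut between the quaternary ring carbon C6 and C7. This gives the cyclic peroxycarbenium ion 19, generated from the methoxy peroxyketal 11, and the complete C7–C15 chain as the cyclopropyl silyl ether 18, a homoenol of the C9 ketone. No C–O bond is formed at C6, so the methyl/chain discrimination problem disappears: the methyl is already on the cation and the chain enters as the nucleophile. The forward reaction has to deliver the chain axially, cis to the C3 arm, which gives 6R by relay from C3. It joins two fragments of similar size and ends the synthesis, so nothing has to survive after it.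

**C1 oxidation level.** Ester 11 is taken back through acid 10 to the vinyl compound 8. The vinyl group stands for C1 because a C1 ester would make C2–H acidic and invite E1cB loss of the C3 leaving group during ring closure.

**O2–C3 (ring closure).** The dioxane ring of 8 is opened at the O2–C3 bond to the hydroperoxy ketal 6, whose peroxide anion displaces a secondary mesylate in a 6-exo-tet closure with inversion. The C6 ketal centre that forms here need not be controlled, because step 12 planarises it. Compound 6 comes from ketone 5 by peroxyketalisation, and 5 from alcohol 4 by mesylation.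

**C2–C3 (both stereocentres from one reagent).** Alcohol 4 is cut between C2 and C3 to the keto aldehyde 2 and a chiral (Z)-crotylboron reagent. One reagent-controlled event sets C2 and the carbinol centre, syn, in the absolute sense that the later inversion at C3 converts into the anti (2S,3S) array. Compound 2 comes from the commercial hydroxy ketone 1 by oxidation.

**Chain fragment.** Silyl ether 18 is taken back through cyclopropanol 17 and its ketal 16 to ester 15, by a Kulinkovich cyclopropanation that turns the ester carbon into C9 and adds C7 and C8. Ester 15 is cut at C10–C11 to the enolate of ester 12 and the chloride 13, which creates the gem-dimethyl quaternary carbon C10 by alkylation.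

## Alternatives that were turned down

**Alternative 1:** (textbook) Disconnection of O2–C3 by intramolecular oxa-Michael addition and of O1–C6 by cobalt-catalysed hydroperoxysilylation (Mukaiyama–Isayama, Co(thd)2/O2/Et3SiH). The triene ester A1 would be assembled from a commercial C13 cyclohexenyl methyl ketone, converted into the tertiary hydroperoxide A2, cyclised with base, and the cyclohexene ozonised at the end. The route is short, but it was turned down for three reasons:
- C6 is formed through a radical and is racemic.
- In the chair transition state of the 6-exo closure the two arms on C6 (CH3 and CH2CH2R) have the same steric demand, so C3 forms without bias relative to C6.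
- C2 is set by an uncontrolled enolate protonation.

The outcome would be four racemic diastereomers, with no handle for a single enantiomer short of resolution.

**Alternative 2:** Disconnection of both C–O bonds at once by a singlet-oxygen [4+2] cycloaddition to the diene A3, giving the 3,6-dihydro-1,2-dioxine A4, followed by diimide reduction. A suprafacial cycloaddition would relate C3 and C6 through the diene geometry. The chain must then be "outside" and the 6-methyl "inside" (cis to C4). An inside methyl clashes with C3–H in the s-cis conformer that the cycloaddition needs, and the trisubstituted terminus offers allylic hydrogens on 6-CH3 and C7 for the faster ene reaction. Facial control by the lone C2 stereocentre on an acyclic diene is weak. The approach was turned down.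

**Alternative 3:** The reverse relay: disconnection of C2–C3 by addition of an auxiliary-bound propionate enolate to a peroxycarbenium ion at C3, generated from the cyclic peroxyacetal A5. A5 already carries the quaternary C6 with the chain masked as a trimethylcyclohexene. This would set C2 and C3 together and bring the ester in directly. It was turned down because C6 cannot steer the cation: its two arms populate the pseudo-axial and pseudo-equatorial positions equally, so C3 forms without preference relative to C6. C6 itself would be racemic, since its hydroperoxide can only be made through a tertiary cation. Even a fully reagent-controlled enolate would give a 1:1 mixture of C6 epimers.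

Key step: step 12

## Route

Remark: the ketal carbon C6 of compounds 6–11 forms as a mixture of epimers and is left unspecified in names and SMILES; both epimers give the same cation 19 in step 12.

Step 1
Reactants: 1 5-hydroxypentan-2-one
Product: 2 4-oxopentanal
Conditions: TEMPO (10 mol%), PhI(OAc)2 (1.1 equiv), CH2Cl2, rt
Reagents that add atoms: none
Why: The TEMPO/PhI(OAc)2 oxidation of the primary alcohol stops at the aldehyde and leaves the methyl ketone alone; the keto aldehyde is used promptly to avoid self-aldol reaction.

Step 2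
Reactants: 2 4-oxopentanal
Product: 4 (5R,6R)-5-hydroxy-6-methyloct-7-en-2-one, via borinic ester adduct 3 (not isolated)
Conditions: cis-but-2-ene, KOtBu, n-BuLi, THF, −78 → −45 °C; (−)-Ipc2BOMe, −78 °C; BF3·OEt2; then 2, −78 °C; NaBO3·4H2O, THF/H2O, rt
Reagents that add atoms: (Z)-crotyldiisopinocampheylborane (made in the flask), C/C=C\CB([C@@H]1C[C@@H]2C[C@H]([C@H]1C)C2(C)C)[C@@H]1C[C@@H]2C[C@H]([C@H]1C)C2(C)C
Why: Brown (Z)-crotylboration through a Zimmerman–Traxler chair: the Z geometry gives the 5,6-syn adduct, and the isopinocampheyl groups derived from (+)-α-pinene direct attack to the si face of the aldehyde, which sets 5R and 6R. Crotylboranes of this type add to aldehydes far faster than to a methyl ketone at −78 °C.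

Step 3
Reactants: 4 (5R,6R)-5-hydroxy-6-methyloct-7-en-2-one
Product: 5 (3R,4R)-3-methyl-7-oxooct-1-en-4-yl methanesulfonate
Conditions: MsCl, Et3N, CH2Cl2, 0 °C
Reagents that add atoms: methanesulfonyl chloride, CS(=O)(=O)Cl
Why: Standard mesylation turns the carbinol oxygen at the future C3 into a leaving group without touching either stereocentre; the ketone and the vinyl group are inert.

Step 4
Reactants: 5 (3R,4R)-3-methyl-7-oxooct-1-en-4-yl methanesulfonate
Product: 6 (3R,4R)-7-hydroperoxy-7-methoxy-3-methyloct-1-en-4-yl methanesulfonate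
Conditions: urea·H2O2 (5 equiv), Sc(OTf)3 (10 mol%), MeOH, rt
Reagents that add atoms: hydrogen peroxide (as the urea adduct), OO; methanol, CO
Why: Lewis-acid-catalysed peroxyketalisation of a methyl ketone in methanol gives the α-methoxy hydroperoxide; the mesylate and the alkene do not react under these neutral to weakly acidic conditions.

Step 5
Reactants: 6 (3R,4R)-7-hydroperoxy-7-methoxy-3-methyloct-1-en-4-yl methanesulfonate
Product: 8 (3S)-3-[(2R)-but-3-en-2-yl]-6-methoxy-6-methyl-1,2-dioxane, via potassium peroxide salt 7 (not isolated)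
Conditions: KOtBu (1.0 equiv), 18-crown-6, THF, 0 °C → rt
Reagents that add atoms: none
Why: Intramolecular alkylation of a hydroperoxy ketal anion by a sulfonate (6-exo-tet SN2) closes the dioxane with inversion at C3, which gives 3S and the anti C2/C3 relationship. The peroxide anion is a strong nucleophile but a weak base, and without a carbonyl group at C1 the C2–H is not acidic, so substitution should outrun elimination.

Step 6
Reactants: 8 (3S)-3-[(2R)-but-3-en-2-yl]-6-methoxy-6-methyl-1,2-dioxane
Product: 10 (2S)-2-[(3S)-6-methoxy-6-methyl-1,2-dioxan-3-yl]propanoic acid, via aldehyde 9 (not isolated)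
Conditions: O3, MeCN/H2O (9:1), 0 °C; then NaClO2, NaH2PO4, rt
Reagents that add atoms: ozone, [O-][O+]=O; water, O; sodium chlorite, [Na+].[O-]Cl=O
Why: Ozonolysis in aqueous acetonitrile gives the aldehyde directly by capture of the carbonyl oxide with water, and chlorite (Pinnick oxidation) takes it on to the acid in the same flask, with the hydrogen peroxide formed acting as hypochlorite scavenger. Dialkyl peroxides and peroxyketals are inert to both oxidants, and the short-lived aldehyde is kept at about pH 4, where neither epimerisation at C2 nor β-elimination of the peroxide is expected.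

Step 7
Reactants: 10 (2S)-2-[(3S)-6-methoxy-6-methyl-1,2-dioxan-3-yl]propanoic acid
Product: 11 methyl (2S)-2-[(3S)-6-methoxy-6-methyl-1,2-dioxan-3-yl]propanoate
Conditions: TMSCHN2, toluene/MeOH (3:1), 0 °C
Reagents that add atoms: (trimethylsilyl)diazomethane, C[Si](C)(C)C=[N+]=[N-]
Why: Esterification with the diazo reagent needs neither base nor strong acid, so the β-peroxy ester and the peroxyketal are not put at risk.

Step 8
Reactants: 12 methyl 2-methylpropanoate; 13 2-(3-chloropropyl)-2-methyl-1,3-dioxolane
Product: 15 methyl 2,2-dimethyl-5-(2-methyl-1,3-dioxolan-2-yl)pentanoate, via lithium enolate 14 (not isolated)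
Conditions: LDA, THF, −78 °C; then 13, NaI (10 mol%), DMPU, −78 °C → rt
Reagents that add atoms: none
Why: Alkylation of the tetrasubstituted ester enolate with a primary halide (iodide catalysis) creates the gem-dimethyl quaternary carbon C10; the ketal protects the future C14 ketone.

Step 9
Reactants: 15 methyl 2,2-dimethyl-5-(2-methyl-1,3-dioxolan-2-yl)pentanoate
Product: 16 1-[2-methyl-5-(2-methyl-1,3-dioxolan-2-yl)pentan-2-yl]cyclopropan-1-ol
Conditions: EtMgBr (3 equiv), Ti(OiPr)4 (0.3 equiv), THF, 0 °C → rt; aq. NH4Cl
Reagents that add atoms: ethylmagnesium bromide, CC[Mg]Br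
Why: Kulinkovich cyclopropanation: the titanacyclopropane formed from EtMgBr and Ti(OiPr)4 adds twice to the ester carbonyl, which turns the ester carbon into C9 and delivers C7 and C8 as the ring methylenes. The ketal is inert.

Step 10
Reactants: 16 1-[2-methyl-5-(2-methyl-1,3-dioxolan-2-yl)pentan-2-yl]cyclopropan-1-ol
Product: 17 6-(1-hydroxycyclopropyl)-6-methylheptan-2-one
Conditions: PPTS (cat.), acetone/H2O (9:1), 40 °C
Reagents that add atoms: water, O
Why: Mild acid-catalysed ketal hydrolysis frees the C14 methyl ketone; tertiary cyclopropanols tolerate pyridinium tosylate, which is too weak to open the ring.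

Step 11
Reactants: 17 6-(1-hydroxycyclopropyl)-6-methylheptan-2-one
Product: 18 6-methyl-6-[1-(trimethylsilyloxy)cyclopropyl]heptan-2-one
Conditions: 1-(trimethylsilyl)imidazole, CH2Cl2, rt
Reagents that add atoms: 1-(trimethylsilyl)imidazole, C[Si](C)(C)n1ccnc1
Why: The N-silylimidazole silylates the hindered tertiary cyclopropanol under neutral conditions, so the base-labile cyclopropanol does not open and the methyl ketone is not enolised.

Step 12
Reactants: 11 methyl (2S)-2-[(3S)-6-methoxy-6-methyl-1,2-dioxan-3-yl]propanoate; 18 6-methyl-6-[1-(trimethylsilyloxy)cyclopropyl]heptan-2-one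
Product: 21 methyl (2S)-2-[(3S,6R)-6-(4,4-dimethyl-3,8-dioxononyl)-6-methyl-1,2-dioxan-3-yl]propanoate (diacarperoxide B), via peroxycarbenium ion 19 (not isolated), via silyloxycarbenium ion 20 (not isolated)
Conditions: TMSOTf (0.2 equiv), 2,6-di-tert-butyl-4-methylpyridine (0.1 equiv), CH2Cl2, −78 → −40 °C; aq. NaHCO3
Reagents that add atoms: none
Why: Proposed new method: TMSOTf ionises the methoxy group of either C6 epimer of 11 to the planar 1,2-dioxan-3-ylium (peroxycarbenium) ion 19, whose C6 is attacked by a methylene carbon of the donor cyclopropane 18 with cleavage of the bond to the siloxy-bearing carbon (SE2 ring opening); the resulting silyloxycarbenium ion 20 gives up Me3Si+ to triflate, which regenerates the silyl triflate and leaves the C9 ketone. The closest known reaction types are the Lewis-acid-mediated substitution of 3-alkoxy-1,2-dioxanes and 3-alkoxy-1,2-dioxolanes by allylsilanes and silyl enol ethers, and the intramolecular addition of cyclopropyl silyl ethers (homoenols) to oxocarbenium ions; their intermolecular combination on a peroxyketal is what is new. No ring is closed in this step: the three-membered ring opens and the dioxane is kept. The only new stereocentre is C6: the cation should react through the half-chair that holds the C3 propanoate arm pseudo-equatorial, and the nucleophile should enter along the axial trajectory that leads directly to a chair, which places the C7 chain axial and cis to the C3 arm and leaves the 6-methyl equatorial, that is 6R (the 1,4-cis outcome known for 4-alkyl tetrahydropyranyl cations). The step needs chemoselectivity for the cation in the presence of an ester and two ketones; the strained, oxygen-activated C–C bond of 18 is the only strong carbon nucleophile present, and the free C14 ketone is a far weaker electrophile than 19 and too remote for internal capture (eight-membered ring). Titanium and tin halides are avoided because they would convert 18 into unreactive metal homoenolates, and the hindered pyridine removes adventitious TfOH that would otherwise protonolyse 18.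

## Compound list

1 | 5-hydroxypentan-2-one | CC(=O)CCCO | starting material
2 | 4-oxopentanal | CC(=O)CCC=O | intermediate
3 | (3R,4R)-3-methyl-7-oxooct-1-en-4-yl bis(isopinocampheyl)borinate (isopinocampheyl groups from (+)-α-pinene) | CC(=O)CC[C@@H](OB([C@@H]1C[C@@H]2C[C@H]([C@H]1C)C2(C)C)[C@@H]1C[C@@H]2C[C@H]([C@H]1C)C2(C)C)[C@H](C)C=C | intermediate (not isolated)
4 | (5R,6R)-5-hydroxy-6-methyloct-7-en-2-one | CC(=O)CC[C@@H](O)[C@H](C)C=C | intermediate
5 | (3R,4R)-3-methyl-7-oxooct-1-en-4-yl methanesulfonate | CC(=O)CC[C@@H](OS(C)(=O)=O)[C@H](C)C=C | intermediate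
6 | (3R,4R)-7-hydroperoxy-7-methoxy-3-methyloct-1-en-4-yl methanesulfonate | COC(C)(OO)CC[C@@H](OS(C)(=O)=O)[C@H](C)C=C | intermediate
7 | potassium peroxide salt of 6 | [K+].COC(C)(O[O-])CC[C@@H](OS(C)(=O)=O)[C@H](C)C=C | intermediate (not isolated)
8 | (3S)-3-[(2R)-but-3-en-2-yl]-6-methoxy-6-methyl-1,2-dioxane | C=C[C@@H](C)[C@@H]1CCC(C)(OC)OO1 | intermediate
9 | (2S)-2-[(3S)-6-methoxy-6-methyl-1,2-dioxan-3-yl]propanal | O=C[C@@H](C)[C@@H]1CCC(C)(OC)OO1 | intermediate (not isolated)
10 | (2S)-2-[(3S)-6-methoxy-6-methyl-1,2-dioxan-3-yl]propanoic acid | OC(=O)[C@@H](C)[C@@H]1CCC(C)(OC)OO1 | intermediate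
11 | methyl (2S)-2-[(3S)-6-methoxy-6-methyl-1,2-dioxan-3-yl]propanoate | COC(=O)[C@@H](C)[C@@H]1CCC(C)(OC)OO1 | intermediate
12 | methyl 2-methylpropanoate | COC(=O)C(C)C | starting material
13 | 2-(3-chloropropyl)-2-methyl-1,3-dioxolane | CC1(CCCCl)OCCO1 | starting material
14 | lithium 1-methoxy-2-methylprop-1-en-1-olate | [Li+].COC([O-])=C(C)C | intermediate (not isolated)
15 | methyl 2,2-dimethyl-5-(2-methyl-1,3-dioxolan-2-yl)pentanoate | COC(=O)C(C)(C)CCCC1(C)OCCO1 | intermediate
16 | 1-[2-methyl-5-(2-methyl-1,3-dioxolan-2-yl)pentan-2-yl]cyclopropan-1-ol | CC1(CCCC(C)(C)C2(O)CC2)OCCO1 | intermediate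
17 | 6-(1-hydroxycyclopropyl)-6-methylheptan-2-one | CC(=O)CCCC(C)(C)C1(O)CC1 | intermediate
18 | 6-methyl-6-[1-(trimethylsilyloxy)cyclopropyl]heptan-2-one | CC(=O)CCCC(C)(C)C1(O[Si](C)(C)C)CC1 | intermediate
19 | (6S)-6-[(2S)-1-methoxy-1-oxopropan-2-yl]-3-methyl-1,2-dioxan-3-ylium triflate | COC(=O)[C@@H](C)[C@@H]1CCC(C)=[O+]O1.[O-]S(=O)(=O)C(F)(F)F | intermediate (not isolated)
20 | O-trimethylsilyl oxocarbenium ion at C9 of 21, triflate | COC(=O)[C@@H](C)[C@@H]1CC[C@](C)(CCC(=[O+][Si](C)(C)C)C(C)(C)CCCC(C)=O)OO1.[O-]S(=O)(=O)C(F)(F)F | intermediate (not isolated)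
21 | methyl (2S)-2-[(3S,6R)-6-(4,4-dimethyl-3,8-dioxononyl)-6-methyl-1,2-dioxan-3-yl]propanoate (diacarperoxide B) | COC(=O)[C@@H](C)[C@@H]1CC[C@](C)(CCC(=O)C(C)(C)CCCC(C)=O)OO1 | target

## Step count and least certain steps

Total step count: 12 (ring fragment 7, chain fragment 4, coupling 1). Longest linear sequence: 8 (steps 1–7 and 12).

**Step 12 (key step, Proposed new method).**
- What may go wrong: protonolysis of the cyclopropyl silyl ether by traces of acid faster than C–C bond formation; fragmentation or deprotonation of the peroxycarbenium ion before it is captured; loss of facial selectivity through equatorial attack by the hindered nucleophile.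
- Fallback (known chemistry, from 11 back to 21): the chain is introduced as a silyl enol ether, a nucleophile class known to substitute alkoxydioxanes, and the 1,6-diketone is carried as a trimethylcyclohexene.
  - β-Cyclocitral and MeMgBr give 1-(2,6,6-trimethylcyclohex-1-en-1-yl)ethan-1-ol F1.
  - MnO2 oxidation gives 1-(2,6,6-trimethylcyclohex-1-en-1-yl)ethan-1-one F2.
  - LDA/TMSCl gives trimethyl{[1-(2,6,6-trimethylcyclohex-1-en-1-yl)ethenyl]oxy}silane F3.
  - Compound 11 and F3 with TMSOTf at −78 °C should give, by the same axial attack, methyl (2S)-2-[(3S,6R)-6-methyl-6-[2-oxo-2-(2,6,6-trimethylcyclohex-1-en-1-yl)ethyl]-1,2-dioxan-3-yl]propanoate F4.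
  - Luche reduction (NaBH4, CeCl3·7H2O, MeOH) gives methyl (2S)-2-[(3S,6R)-6-[2-hydroxy-2-(2,6,6-trimethylcyclohex-1-en-1-yl)ethyl]-6-methyl-1,2-dioxan-3-yl]propanoate F5.
  - Ionic hydrogenation of the allylic alcohol (Et3SiH, BF3·OEt2, CH2Cl2, −78 °C; hydride to the less hindered allyl terminus) gives methyl (2S)-2-[(3S,6S)-6-methyl-6-[2-(2,6,6-trimethylcyclohex-1-en-1-yl)ethyl]-1,2-dioxan-3-yl]propanoate F6.
  - Ozonolysis of the tetrasubstituted alkene (O3, CH2Cl2, −78 °C; Me2S) opens the ring to the C9 and C14 ketones of 21.

**Step 5.**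
- What may go wrong: slow substitution at the β-branched secondary carbon, so that E2 elimination toward the conjugated diene or reversion of the hydroperoxy ketal takes over.
- Fallback (from 2 back to 8): two inversions replace one.
  - Crotylboration of 2 with the (E)-crotylborane made from trans-but-2-ene and (+)-Ipc2BOMe gives (5S,6R)-5-hydroxy-6-methyloct-7-en-2-one F7.
  - Appel iodination (I2, PPh3, imidazole) with inversion gives (5R,6R)-5-iodo-6-methyloct-7-en-2-one F8.
  - Peroxyketalisation as in step 4 gives (3R,4R)-7-hydroperoxy-4-iodo-7-methoxy-3-methyloct-1-ene F9.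
  - Silver-assisted cyclisation (Ag2O, CH2Cl2) with a second inversion gives 8.

**Step 6.**
- What may go wrong: hydrolysis or ionisation of the methoxy peroxyketal in the aqueous, weakly acidic oxidation medium, and β-elimination of the peroxide from the aldehyde before it is oxidised.
- Fallback (from 8 back to 21): the oxidation is moved behind the coupling, where no peroxyketal is left.
  - Compound 8 is coupled with 18 under the conditions of step 12 (the vinyl group is a poor nucleophile) to give (3S,6R)-3-[(2R)-but-3-en-2-yl]-6-(4,4-dimethyl-3,8-dioxononyl)-6-methyl-1,2-dioxane F10.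
  - Ozonolysis and chlorite oxidation as in step 6 give (2S)-2-[(3S,6R)-6-(4,4-dimethyl-3,8-dioxononyl)-6-methyl-1,2-dioxan-3-yl]propanoic acid F11.
  - TMSCHN2 gives 21.

**Step 9.**
- What may go wrong: slow insertion of the neopentyl-type ester carbonyl into the titanacyclopropane, so that the reagent is consumed unproductively.
- Fallback (from 13 back to 16): the cyclopropane is built by carbenoid addition to an enol ether.
  - Lithiated isobutyronitrile and 13 give 2,2-dimethyl-5-(2-methyl-1,3-dioxolan-2-yl)pentanenitrile F12.
  - MeLi followed by mild hydrolysis of the ketimine gives 3,3-dimethyl-6-(2-methyl-1,3-dioxolan-2-yl)hexan-2-one F13.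
  - LDA/TMSCl gives {[3,3-dimethyl-6-(2-methyl-1,3-dioxolan-2-yl)hex-1-en-2-yl]oxy}trimethylsilane F14.
  - Simmons–Smith cyclopropanation (Et2Zn, CH2I2) gives trimethyl({1-[2-methyl-5-(2-methyl-1,3-dioxolan-2-yl)pentan-2-yl]cyclopropyl}oxy)silane F15.
  - Buffered fluoride (TBAF, AcOH, THF, 0 °C) gives 16.

## Further compounds

F1 | step 12 | 1-(2,6,6-trimethylcyclohex-1-en-1-yl)ethan-1-ol | CC(O)C1=C(C)CCCC1(C)C
F2 | step 12 | 1-(2,6,6-trimethylcyclohex-1-en-1-yl)ethan-1-one | CC(=O)C1=C(C)CCCC1(C)C
F3 | step 12 | trimethyl{[1-(2,6,6-trimethylcyclohex-1-en-1-yl)ethenyl]oxy}silane | C=C(O[Si](C)(C)C)C1=C(C)CCCC1(C)C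
F4 | step 12 | methyl (2S)-2-[(3S,6R)-6-methyl-6-[2-oxo-2-(2,6,6-trimethylcyclohex-1-en-1-yl)ethyl]-1,2-dioxan-3-yl]propanoate | COC(=O)[C@@H](C)[C@@H]1CC[C@](C)(CC(=O)C2=C(C)CCCC2(C)C)OO1
F5 | step 12 | methyl (2S)-2-[(3S,6R)-6-[2-hydroxy-2-(2,6,6-trimethylcyclohex-1-en-1-yl)ethyl]-6-methyl-1,2-dioxan-3-yl]propanoate | COC(=O)[C@@H](C)[C@@H]1CC[C@](C)(CC(O)C2=C(C)CCCC2(C)C)OO1
F6 | step 12 | methyl (2S)-2-[(3S,6S)-6-methyl-6-[2-(2,6,6-trimethylcyclohex-1-en-1-yl)ethyl]-1,2-dioxan-3-yl]propanoate | COC(=O)[C@@H](C)[C@@H]1CC[C@](C)(CCC2=C(C)CCCC2(C)C)OO1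
F7 | step 5 | (5S,6R)-5-hydroxy-6-methyloct-7-en-2-one | CC(=O)CC[C@H](O)[C@H](C)C=C
F8 | step 5 | (5R,6R)-5-iodo-6-methyloct-7-en-2-one | CC(=O)CC[C@@H](I)[C@H](C)C=C
F9 | step 5 | (3R,4R)-7-hydroperoxy-4-iodo-7-methoxy-3-methyloct-1-ene | COC(C)(OO)CC[C@@H](I)[C@H](C)C=C
F10 | step 6 | (3S,6R)-3-[(2R)-but-3-en-2-yl]-6-(4,4-dimethyl-3,8-dioxononyl)-6-methyl-1,2-dioxane | C=C[C@@H](C)[C@@H]1CC[C@](C)(CCC(=O)C(C)(C)CCCC(C)=O)OO1
F11 | step 6 | (2S)-2-[(3S,6R)-6-(4,4-dimethyl-3,8-dioxononyl)-6-methyl-1,2-dioxan-3-yl]propanoic acid | OC(=O)[C@@H](C)[C@@H]1CC[C@](C)(CCC(=O)C(C)(C)CCCC(C)=O)OO1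
F12 | step 9 | 2,2-dimethyl-5-(2-methyl-1,3-dioxolan-2-yl)pentanenitrile | N#CC(C)(C)CCCC1(C)OCCO1
F13 | step 9 | 3,3-dimethyl-6-(2-methyl-1,3-dioxolan-2-yl)hexan-2-one | CC(=O)C(C)(C)CCCC1(C)OCCO1
F14 | step 9 | {[3,3-dimethyl-6-(2-methyl-1,3-dioxolan-2-yl)hex-1-en-2-yl]oxy}trimethylsilane | C=C(O[Si](C)(C)C)C(C)(C)CCCC1(C)OCCO1
F15 | step 9 | trimethyl({1-[2-methyl-5-(2-methyl-1,3-dioxolan-2-yl)pentan-2-yl]cyclopropyl}oxy)silane | C[Si](C)(C)OC1(CC1)C(C)(C)CCCC1(C)OCCO1
A1 | alternative 1 | methyl (2E)-2-methyl-6-methylidene-8-(2,6,6-trimethylcyclohex-1-en-1-yl)oct-2-enoate | COC(=O)/C(C)=C/CCC(=C)CCC1=C(C)CCCC1(C)C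
A2 | alternative 1 | methyl (2E)-6-hydroperoxy-2,6-dimethyl-8-(2,6,6-trimethylcyclohex-1-en-1-yl)oct-2-enoate | COC(=O)/C(C)=C/CCC(C)(OO)CCC1=C(C)CCCC1(C)C
A3 | alternative 2 | methyl (2S,3E,5E)-2,6,10,10-tetramethyl-9,14-dioxopentadeca-3,5-dienoate | COC(=O)[C@@H](C)/C=C/C=C(\C)CCC(=O)C(C)(C)CCCC(C)=O
A4 | alternative 2 | methyl (2S)-2-[(3S,6S)-6-(4,4-dimethyl-3,8-dioxononyl)-6-methyl-3,6-dihydro-1,2-dioxin-3-yl]propanoate | COC(=O)[C@@H](C)[C@@H]1C=C[C@](C)(CCC(=O)C(C)(C)CCCC(C)=O)OO1
A5 | alternative 3 | 3-methoxy-6-methyl-6-[2-(2,6,6-trimethylcyclohex-1-en-1-yl)ethyl]-1,2-dioxane | COC1CCC(C)(CCC2=C(C)CCCC2(C)C)OO1
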